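**Retrosynthetic overview**
- Feature: C2 of ring C lies between O1 and C1' of ring B. In the ring-opened form (ring A)–O1–CH2–(ring B) its C–H bonds are both α-oxy and benzylic, and they sit six atoms from a carbene centre placed at C3.
- Key disconnection C2–C3: (S)-flavanone 15 ⇒ aryl diazomethyl ketone 14. An enantioselective rhodium-carbenoid 1,6-C–H insertion closes ring C and sets C2, the only stereocentre. Rings A and B are bought as arenes, so ring C is the only ring formed.
- 14 ⇒ methyl ketone 12 by deacylative diazo transfer. 12 ⇒ O1–CH2 bond by Mitsunobu coupling of benzylic alcohol 9 with 4-O-TIPS-resacetophenone 11.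
- 9 ⇒ 3,4-dihydroxybenzaldehyde 1: 4-O-(1,1-dimethylpropargyl) ether, semihydrogenation, aromatic Claisen shift to C5 (prenyl), 4-O-methylation, 3-O-silylation, reduction.
- End game: acid-buffered fluoride removes both TIPS groups without opening ring C.

Key step: step 10

Step 10 takes whichever enantiomer of Rh2(PTTL)4 selects the pro-S benzylic hydrogen of 14. The sense of induction has to be checked on 15.

Step 1
Reactants: 1 3,4-dihydroxybenzaldehyde; 2 3-chloro-3-methylbut-1-yne
Product: 3 3-hydroxy-4-[(2-methylbut-3-yn-2-yl)oxy]benzaldehyde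
Conditions: 2 (1.3 equiv), DBU (1.05 equiv), CuCl2·2H2O (5 mol%), MeCN, N2, 0 °C
Reagents that add atoms: none
Why: Copper-catalysed propargylic O-alkylation (etherification through a copper acetylide/allenylidene ion pair), in which one equivalent of DBU ionises only the 4-OH, the more acidic phenol because it is para to the formyl group, while the low temperature holds back a second alkylation and the thermal propargyl Claisen path.

Step 2
Reactants: 3 3-hydroxy-4-[(2-methylbut-3-yn-2-yl)oxy]benzaldehyde
Product: 4 3-hydroxy-4-[(2-methylbut-3-en-2-yl)oxy]benzaldehyde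
Conditions: H2 (1 atm, stopped after 1 equiv), Pd/CaCO3 poisoned with Pb(OAc)2 (Lindlar catalyst), quinoline, EtOAc, rt
Reagents that add atoms: none
Why: Lindlar semihydrogenation, in which the poisoned palladium surface takes the terminal alkyne to the vinyl group and stops there, leaving the aldehyde and the tertiary aryl ether untouched.

Step 3
Reactants: 4 3-hydroxy-4-[(2-methylbut-3-en-2-yl)oxy]benzaldehyde
Product: 6 3,4-dihydroxy-5-(3-methylbut-2-enyl)benzaldehyde, via ortho-dienone 5 (not isolated)
Conditions: PhNEt2, Ar, 150 °C; cold dilute HCl wash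
Reagents that add atoms: none
Why: Aromatic Claisen rearrangement, in which the [3,3] shift carries the allyl unit with inversion of its termini to C5, the only free ortho position of the 4-O ether, so the 1,1-dimethylallyl ether becomes a linear prenyl group, dienone 5 tautomerises to the catechol, and the basic solvent suppresses acid-induced loss of isoprene and chroman formation.

Step 4
Reactants: 6 3,4-dihydroxy-5-(3-methylbut-2-enyl)benzaldehyde
Product: 7 3-hydroxy-4-methoxy-5-(3-methylbut-2-enyl)benzaldehyde
Conditions: MeI (1.05 equiv), Li2CO3 (1.2 equiv), DMF, 45 °C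
Reagents that add atoms: iodomethane, CI
Why: Site-selective Williamson methylation, in which the weak base ionises only the 4-OH (para to CHO and clearly the more acidic), a selectivity established for protocatechualdehyde and its 5-substituted congeners, so one equivalent of MeI caps O4 and leaves O3 free.

Step 5
Reactants: 7 3-hydroxy-4-methoxy-5-(3-methylbut-2-enyl)benzaldehyde
Product: 8 4-methoxy-3-(3-methylbut-2-enyl)-5-(triisopropylsilyloxy)benzaldehyde
Conditions: TIPSCl, imidazole, DMF, rt
Reagents that add atoms: triisopropylsilyl chloride, CC(C)[Si](Cl)(C(C)C)C(C)C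
Why: Imidazole-assisted silylation of a phenol, with TIPS chosen because it should survive hydride, Mitsunobu conditions, lithium amide and the carbenoid, and because it blocks O–H insertion in step 10.

Step 6
Reactants: 8 4-methoxy-3-(3-methylbut-2-enyl)-5-(triisopropylsilyloxy)benzaldehyde
Product: 9 [4-methoxy-3-(3-methylbut-2-enyl)-5-(triisopropylsilyloxy)phenyl]methanol
Conditions: NaBH4, THF–MeOH, 0 °C
Reagents that add atoms: none
Why: Borohydride 1,2-reduction of an aryl aldehyde, to which the trisubstituted olefin and the aryl silyl ether are inert.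

Step 7
Reactants: 10 2',4'-dihydroxyacetophenone
Product: 11 1-[2-hydroxy-4-(triisopropylsilyloxy)phenyl]ethanone
Conditions: TIPSCl (1.05 equiv), imidazole, CH2Cl2, 0 °C to rt
Reagents that add atoms: triisopropylsilyl chloride, CC(C)[Si](Cl)(C(C)C)C(C)C
Why: Site-selective silylation, in which the 2-OH is tied up in a hydrogen bond to the acetyl oxygen and is hindered, so the bulky silyl chloride reacts only at the 4-OH.

Step 8
Reactants: 9 [4-methoxy-3-(3-methylbut-2-enyl)-5-(triisopropylsilyloxy)phenyl]methanol; 11 1-[2-hydroxy-4-(triisopropylsilyloxy)phenyl]ethanone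
Product: 12 1-{2-[4-methoxy-3-(3-methylbut-2-enyl)-5-(triisopropylsilyloxy)benzyloxy]-4-(triisopropylsilyloxy)phenyl}ethanone
Conditions: PPh3, DIAD, THF, 0 °C to rt
Reagents that add atoms: none
Why: Mitsunobu etherification, in which the primary benzylic alcohol is activated as its oxyphosphonium salt and displaced by the 2-OH phenol under essentially neutral conditions, avoiding both a labile 4-methoxybenzyl-type halide and carbonate bases that could strip the para-acyl aryl silyl ether and divert alkylation to O4.

Step 9
Reactants: 12 1-{2-[4-methoxy-3-(3-methylbut-2-enyl)-5-(triisopropylsilyloxy)benzyloxy]-4-(triisopropylsilyloxy)phenyl}ethanone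
Product: 14 2-diazo-1-{2-[4-methoxy-3-(3-methylbut-2-enyl)-5-(triisopropylsilyloxy)benzyloxy]-4-(triisopropylsilyloxy)phenyl}ethanone, via trifluoroacetyl diketone 13 (not isolated)
Conditions: LiN(SiMe3)2, THF, −78 °C, then CF3CO2CH2CF3; cold dilute HCl quench; crude 13, 4-acetamidobenzenesulfonyl azide, Et3N, H2O (1 equiv), MeCN–CH2Cl2, rt; no hydroxide wash
Reagents that add atoms: 4-acetamidobenzenesulfonyl azide, CC(=O)Nc1ccc(cc1)S(=O)(=O)N=[N+]=[N-] (the two diazo nitrogens of 14); 2,2,2-trifluoroethyl trifluoroacetate, O=C(OCC(F)(F)F)C(F)(F)F (the CF3CO group of 13 only)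
Why: Deacylative (detrifluoroacetylative) Regitz diazo transfer, in which the kinetic lithium enolate of the methyl ketone is C-trifluoroacetylated to the activated 1,3-diketone 13, which takes the diazo group from the sulfonyl azide under mild amine base and sheds the trifluoroacetyl group, a sequence that works where direct transfer to a simple methyl ketone does not.

Step 10
Reactants: 14 2-diazo-1-{2-[4-methoxy-3-(3-methylbut-2-enyl)-5-(triisopropylsilyloxy)benzyloxy]-4-(triisopropylsilyloxy)phenyl}ethanone
Product: 15 (2S)-2-[4-methoxy-3-(3-methylbut-2-enyl)-5-(triisopropylsilyloxy)phenyl]-7-(triisopropylsilyloxy)chroman-4-one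
Conditions: Rh2(PTTL)4 (2 mol%, the enantiomer that delivers the (2S)-flavanone), 4 Å sieves, CH2Cl2, 0 °C, 14 added by syringe pump over 5 h (final about 5 mM)
Reagents that add atoms: none
Why: The diazo carbon of 14 attacks a free axial site of Rh2(PTTL)4 (divalent rhodium), N2 departs, and the electrophilic carbenoid carbon (the future C3) engages one benzylic C–H bond of the O1–CH2–ring B unit in a concerted but asynchronous three-centre transition state with hydride-like character, so the C2–C3 and C3–H bonds form together, with retention at C2, and the catalyst is released. The closest known reaction type is the chiral dirhodium tetracarboxylate catalysed intramolecular C–H insertion of 2-alkoxyaryl diazoketones, which gives 2-substituted chroman-4-ones. Ring C closes as a six-membered ring by 1,6-insertion (C3, C4, C4a, C8a, O1, C2), and the usual five-membered mode is shut off because the atom it would need is O1, which bears no hydrogen. C2 is set by catalyst control: the four N-phthaloyl-tert-leucinate ligands wall in the carbenoid so that only one of the two enantiotopic benzylic hydrogens, the pro-S one that leads to 2S with retention, can reach it. Insertion has to win over attack of the O1 lone pair on the carbenoid (five-membered oxonium ylide, then Stevens 1,2-benzyl shift), cyclopropanation of the prenyl olefin, Buchner attack on ring B and carbene dimerisation. The substrate helps because O1 is a poor donor (its lone pair is drawn into ring A by the ortho acyl group), the C–H bond is activated by both O1 and electron-rich ring B, C3 carries no second acceptor that would favour ylide chemistry, both phenols are masked against O–H insertion, the olefin can be reached within the molecule only through a ring of eleven or more atoms, and slow addition at high dilution in a non-aromatic solvent starves the bimolecular paths.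

Step 11
Reactants: 15 (2S)-2-[4-methoxy-3-(3-methylbut-2-enyl)-5-(triisopropylsilyloxy)phenyl]-7-(triisopropylsilyloxy)chroman-4-one
Product: 16 erylatissin C, (2S)-7-hydroxy-2-[3-hydroxy-4-methoxy-5-(3-methylbut-2-enyl)phenyl]chroman-4-one
Conditions: Bu4NF (2.2 equiv), AcOH (2.5 equiv), THF, 0 °C; pH 6–7 work-up
Reagents that add atoms: none
Why: Fluoride desilylation buffered with acetic acid, in which Si–F bond formation frees both phenols while the acid keeps the medium from turning basic, so enolisation at C3 and retro-oxa-Michael opening to the chalcone, which would racemise C2, are not triggered.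

**Compound list**
1 | 3,4-dihydroxybenzaldehyde | O=Cc1ccc(O)c(O)c1 | starting material
2 | 3-chloro-3-methylbut-1-yne | CC(C)(Cl)C#C | starting material
3 | 3-hydroxy-4-[(2-methylbut-3-yn-2-yl)oxy]benzaldehyde | O=Cc1ccc(OC(C)(C)C#C)c(O)c1 | intermediate
4 | 3-hydroxy-4-[(2-methylbut-3-en-2-yl)oxy]benzaldehyde | O=Cc1ccc(OC(C)(C)C=C)c(O)c1 | intermediate
5 | 3-hydroxy-5-(3-methylbut-2-enyl)-4-oxocyclohexa-1,5-diene-1-carbaldehyde type ortho-dienone (racemic, transient) | O=CC1=CC(CC=C(C)C)C(=O)C(O)=C1 | intermediate (not isolated)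
6 | 3,4-dihydroxy-5-(3-methylbut-2-enyl)benzaldehyde | O=Cc1cc(O)c(O)c(CC=C(C)C)c1 | intermediate
7 | 3-hydroxy-4-methoxy-5-(3-methylbut-2-enyl)benzaldehyde | COc1c(O)cc(C=O)cc1CC=C(C)C | intermediate
8 | 4-methoxy-3-(3-methylbut-2-enyl)-5-(triisopropylsilyloxy)benzaldehyde | COc1c(O[Si](C(C)C)(C(C)C)C(C)C)cc(C=O)cc1CC=C(C)C | intermediate
9 | [4-methoxy-3-(3-methylbut-2-enyl)-5-(triisopropylsilyloxy)phenyl]methanol | COc1c(O[Si](C(C)C)(C(C)C)C(C)C)cc(CO)cc1CC=C(C)C | intermediate
10 | 2',4'-dihydroxyacetophenone | CC(=O)c1ccc(O)cc1O | starting material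
11 | 1-[2-hydroxy-4-(triisopropylsilyloxy)phenyl]ethanone | CC(=O)c1ccc(O[Si](C(C)C)(C(C)C)C(C)C)cc1O | intermediate
12 | 1-{2-[4-methoxy-3-(3-methylbut-2-enyl)-5-(triisopropylsilyloxy)benzyloxy]-4-(triisopropylsilyloxy)phenyl}ethanone | COc1c(O[Si](C(C)C)(C(C)C)C(C)C)cc(COc2cc(O[Si](C(C)C)(C(C)C)C(C)C)ccc2C(C)=O)cc1CC=C(C)C | intermediate
13 | 4,4,4-trifluoro-1-{2-[4-methoxy-3-(3-methylbut-2-enyl)-5-(triisopropylsilyloxy)benzyloxy]-4-(triisopropylsilyloxy)phenyl}butane-1,3-dione | COc1c(O[Si](C(C)C)(C(C)C)C(C)C)cc(COc2cc(O[Si](C(C)C)(C(C)C)C(C)C)ccc2C(=O)CC(=O)C(F)(F)F)cc1CC=C(C)C | intermediate (not isolated)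
14 | 2-diazo-1-{2-[4-methoxy-3-(3-methylbut-2-enyl)-5-(triisopropylsilyloxy)benzyloxy]-4-(triisopropylsilyloxy)phenyl}ethanone | COc1c(O[Si](C(C)C)(C(C)C)C(C)C)cc(COc2cc(O[Si](C(C)C)(C(C)C)C(C)C)ccc2C(=O)C=[N+]=[N-])cc1CC=C(C)C | intermediate
15 | (2S)-2-[4-methoxy-3-(3-methylbut-2-enyl)-5-(triisopropylsilyloxy)phenyl]-7-(triisopropylsilyloxy)chroman-4-one | COc1c(O[Si](C(C)C)(C(C)C)C(C)C)cc([C@@H]2CC(=O)c3ccc(O[Si](C(C)C)(C(C)C)C(C)C)cc3O2)cc1CC=C(C)C | intermediate
16 | erylatissin C, (2S)-7-hydroxy-2-[3-hydroxy-4-methoxy-5-(3-methylbut-2-enyl)phenyl]chroman-4-one | COc1c(O)cc([C@@H]2CC(=O)c3ccc(O)cc3O2)cc1CC=C(C)C | target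

**Step count**
- Total step count: 11.
- Longest linear sequence: 10 (steps 1–6 and 8–11, from 1).

**Steps most likely to fail**

Risk 1, step 10 (key step).
- What may go wrong: the O1 lone pair captures the carbenoid and the benzyl group then migrates. An unsubstituted, acceptor-only carbenoid may discriminate weakly between the two enantiotopic hydrogens. The prenyl olefin may be consumed.
- The fallback gives up carbene chemistry for an organocatalytic oxa-Michael closure of ring C. It sets out from aldehyde 8 and comes back at 15.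
- Commercial methyl 2,4-dihydroxybenzoate is silylated at O4 (TIPSCl, imidazole) to methyl 2-hydroxy-4-(triisopropylsilyloxy)benzoate F1.
- Crossed Claisen condensation with excess lithium enolate of tert-butyl acetate (LiN(iPr)2, THF, −78 to 0 °C) should give tert-butyl 3-[2-hydroxy-4-(triisopropylsilyloxy)phenyl]-3-oxopropanoate F2.
- Knoevenagel condensation with 8 (piperidine, AcOH, toluene, 4 Å sieves) should give tert-butyl 2-[2-hydroxy-4-(triisopropylsilyloxy)benzoyl]-3-[4-methoxy-3-(3-methylbut-2-enyl)-5-(triisopropylsilyloxy)phenyl]prop-2-enoate F3.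
- A bifunctional cinchona-alkaloid thiourea, of the pseudoenantiomeric series that delivers 2S (10 mol%, toluene, −25 °C), closes ring C by enantioselective 6-endo-trig oxa-Michael addition. This gives tert-butyl (2S)-2-[4-methoxy-3-(3-methylbut-2-enyl)-5-(triisopropylsilyloxy)phenyl]-4-oxo-7-(triisopropylsilyloxy)chromane-3-carboxylate F4.
- TsOH in toluene at 80 °C then cleaves the tert-butyl ester and decarboxylates to 15.

Risk 2, step 1.
- What may go wrong: site selection between the two phenols may be incomplete. The catecholate may chelate and deactivate the copper. The free 3-OH may add across the alkyne.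
- The fallback replaces the ether/Claisen sequence by cross-coupling. It sets out from 1, bypasses steps 1–5 and comes back at 8.
- Bromination at C5, ortho to the 4-OH and meta to CHO (Br2, AcOH, rt), gives 3-bromo-4,5-dihydroxybenzaldehyde F5.
- Acidity-controlled 4-O-methylation (MeI, Li2CO3, DMF) gives 3-bromo-5-hydroxy-4-methoxybenzaldehyde F6.
- Silylation (TIPSCl, imidazole, DMF) gives 3-bromo-4-methoxy-5-(triisopropylsilyloxy)benzaldehyde F7.
- Stille coupling with tributyl(3-methylbut-2-enyl)stannane (Pd(PPh3)4, DMF, 100 °C) installs the linear prenyl group and gives 8.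

Risk 3, step 8.
- What may go wrong: proton transfer from the hydrogen-bonded phenol may be slow, so the activated alcohol alkylates the reduced azodicarboxylate. The electron-rich oxyphosphonium salt may ionise, with alkylation on carbon.
- The fallback uses halide displacement. It sets out from 9 and comes back at 12.
- Appel bromination (CBr4, PPh3, CH2Cl2, 0 °C) gives 5-(bromomethyl)-2-methoxy-1-(3-methylbut-2-enyl)-3-(triisopropylsilyloxy)benzene F8.
- F8 is used at once to O-alkylate 11 (K2CO3, acetone, rt, short contact time to spare the aryl silyl ethers).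

**Further compounds**
F1 | step 10 | methyl 2-hydroxy-4-(triisopropylsilyloxy)benzoate | COC(=O)c1ccc(O[Si](C(C)C)(C(C)C)C(C)C)cc1O
F2 | step 10 | tert-butyl 3-[2-hydroxy-4-(triisopropylsilyloxy)phenyl]-3-oxopropanoate | CC(C)(C)OC(=O)CC(=O)c1ccc(O[Si](C(C)C)(C(C)C)C(C)C)cc1O
F3 | step 10 | tert-butyl 2-[2-hydroxy-4-(triisopropylsilyloxy)benzoyl]-3-[4-methoxy-3-(3-methylbut-2-enyl)-5-(triisopropylsilyloxy)phenyl]prop-2-enoate (alkene geometry left open) | COc1c(O[Si](C(C)C)(C(C)C)C(C)C)cc(C=C(C(=O)OC(C)(C)C)C(=O)c2ccc(O[Si](C(C)C)(C(C)C)C(C)C)cc2O)cc1CC=C(C)C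
F4 | step 10 | tert-butyl (2S)-2-[4-methoxy-3-(3-methylbut-2-enyl)-5-(triisopropylsilyloxy)phenyl]-4-oxo-7-(triisopropylsilyloxy)chromane-3-carboxylate (C3 epimerisable, left open) | COc1c(O[Si](C(C)C)(C(C)C)C(C)C)cc([C@@H]2C(C(=O)OC(C)(C)C)C(=O)c3ccc(O[Si](C(C)C)(C(C)C)C(C)C)cc3O2)cc1CC=C(C)C
F5 | step 1 | 3-bromo-4,5-dihydroxybenzaldehyde | O=Cc1cc(O)c(O)c(Br)c1
F6 | step 1 | 3-bromo-5-hydroxy-4-methoxybenzaldehyde | COc1c(O)cc(C=O)cc1Br
F7 | step 1 | 3-bromo-4-methoxy-5-(triisopropylsilyloxy)benzaldehyde | COc1c(O[Si](C(C)C)(C(C)C)C(C)C)cc(C=O)cc1Br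
F8 | step 8 | 5-(bromomethyl)-2-methoxy-1-(3-methylbut-2-enyl)-3-(triisopropylsilyloxy)benzene | COc1c(O[Si](C(C)C)(C(C)C)C(C)C)cc(CBr)cc1CC=C(C)C
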